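**Retrosynthetic overview**

1. 7-Methoxydichamanetin (11) comes from the tri-O-benzyl flavanone 10 by hydrogenolysis; no stereocentre is touched after the key step.
2. 10 comes from the diazoketone 9: the C2–C3 bond of ring C is made by enantioselective intramolecular insertion of a rhodium carbene at C3 into a benzylic C–H bond of an O-benzyl group, so a protecting group becomes C2 and ring B.
3. Enabling feature: C2 is a benzylic CH bonded to O1 and C3 sits next to the C4 carbonyl. The hexasubstituted ring A is symmetric about the C4a–C7 axis (oxygen on C5 and C8a, 2-hydroxybenzyl on C6 and C8, OMe on C7). An achiral precursor with two equivalent benzyl ethers therefore gives one constitution whichever ether reacts.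
4. 9 comes from methyl ketone 5 (diazo transfer), 5 from 3 (per-benzylation), and 3 from 1 + 2 (double ortho-quinone methide C-benzylation at the two free positions of ring A).
5. Ring order: ring A is bought, the two side-arm rings are attached first, ring B enters as an O-benzyl group, ring C is closed last.

Key step: step 4

Assumption: compound 1 is taken as commercially available, and the sense of induction of Rh2(PTTL)4 in this insertion cannot be predicted with certainty, so a pilot run settles which of the two mirror-image catalysts is to be used.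

**Step 1**
Reactants: 1 1-(2,6-dihydroxy-4-methoxyphenyl)ethanone; 2 2-hydroxybenzyl alcohol (3 equiv)
Product: 3 1-[2,6-dihydroxy-3,5-bis(2-hydroxybenzyl)-4-methoxyphenyl]ethanone
Conditions: ZnCl2 (anhydrous), 1,4-dioxane, reflux, 2 added in portions
Reagents that add atoms: 2-hydroxybenzyl alcohol, OCc1ccccc1O
Why: Lewis-acid dehydration of 2 should give an ortho-quinone methide that is captured in a double Friedel–Crafts-type benzylation by the two equivalent free positions of the phloroacetophenone ring, each activated by three oxygen substituents, while the acetyl group blocks the remaining position.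

**Step 2**
Reactants: 3 1-[2,6-dihydroxy-3,5-bis(2-hydroxybenzyl)-4-methoxyphenyl]ethanone; 4 benzyl bromide (6 equiv)
Product: 5 1-{2,6-bis(benzyloxy)-3,5-bis[2-(benzyloxy)benzyl]-4-methoxyphenyl}ethanone
Conditions: K2CO3, Bu4NI (cat.), DMF, 70 °C
Reagents that add atoms: benzyl bromide, BrCc1ccccc1
Why: Williamson etherification of all four phenols; the free side-arm phenols should react first and the hydrogen-bonded 2,6-hydroxyls follow with excess reagent in DMF, where O-alkylation is expected over C-alkylation and the methyl ketone is not enolised by carbonate.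

**Step 3**
Reactants: 5 1-{2,6-bis(benzyloxy)-3,5-bis[2-(benzyloxy)benzyl]-4-methoxyphenyl}ethanone; 6 2,2,2-trifluoroethyl trifluoroacetate; 7 4-acetamidobenzenesulfonyl azide
Product: 9 1-{2,6-bis(benzyloxy)-3,5-bis[2-(benzyloxy)benzyl]-4-methoxyphenyl}-2-diazoethanone, via trifluoroacetyl diketone 8 (not isolated)
Conditions: LiN(SiMe3)2, THF, −78 °C, then 6, aq. HCl work-up; crude 8, 7, Et3N, H2O (1 equiv), MeCN, rt
Reagents that add atoms: 4-acetamidobenzenesulfonyl azide, CC(=O)Nc1ccc(cc1)S(=O)(=O)N=[N+]=[N-] (the two diazo nitrogens); 2,2,2-trifluoroethyl trifluoroacetate, O=C(OCC(F)(F)F)C(F)(F)F (trifluoroacetyl group, present in 8 only)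
Why: Detrifluoroacetylative Regitz diazo transfer: Claisen trifluoroacetylation of the lithium enolate of the only enolisable position activates the methyl ketone, and the sulfonyl azide then transfers N2 with loss of the trifluoroacetyl group as the N-acylsulfonamide.

**Step 4**
Reactants: 9 1-{2,6-bis(benzyloxy)-3,5-bis[2-(benzyloxy)benzyl]-4-methoxyphenyl}-2-diazoethanone
Product: 10 (2S)-5-(benzyloxy)-6,8-bis[2-(benzyloxy)benzyl]-7-methoxy-2-phenylchroman-4-one
Conditions: Rh2(PTTL)4 [dirhodium tetrakis(N-phthaloyl-tert-leucinate), divalent rhodium] (1 mol %, used as whichever enantiomer delivers the 2S product), toluene, 4 Å molecular sieves, −20 °C to rt, slow addition of 9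
Reagents that add atoms: none
Why: Loss of N2 from 9 on the dirhodium tetracarboxylate should give an electrophilic rhodium carbene at C3, which inserts into a benzylic C–H bond of a flanking benzyl ether through a concerted, hydride-transfer-like three-centre transition state, forming the C2–C3 bond with retention at C2. The closest known reaction type is the intramolecular C–H insertion of 2-alkoxyaryl α-diazoketones into the O–CH2 group under chiral dirhodium carboxylates of divalent rhodium, which gives 2-substituted chroman-4-ones. Ring C closes by 1,6-insertion to a six-membered ring, the only small ring open to this carbene because the atoms one position nearer are the ether oxygens. The C2 stereocentre is set by the chiral catalyst, which must select the pro-S hydrogen of the benzyl CH2, so that insertion with retention gives 2S. Site selectivity needs no control, because the two benzyl ethers next to the acyl group are equivalent by the symmetry of ring A, and the side-arm benzyl ethers and diarylmethane CH2 groups cannot reach the carbene through a small ring. The selectivity that must be won is insertion over capture of the carbene by the ether oxygen (oxonium ylide, then 1,2-benzyl shift to a 2-benzylbenzofuran-3-one); the twist of the di-ortho-substituted aroyl group out of the ring plane, which holds the carbene over the doubly activated O–CH2–Ph hydrogens, and slow addition at low temperature are expected to favour insertion.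

**Step 5**
Reactants: 10 (2S)-5-(benzyloxy)-6,8-bis[2-(benzyloxy)benzyl]-7-methoxy-2-phenylchroman-4-one
Product: 11 7-methoxydichamanetin, (2S)-5-hydroxy-6,8-bis(2-hydroxybenzyl)-7-methoxy-2-phenylchroman-4-one
Conditions: H2 (1 atm), 10% Pd/C, EtOAc–THF, rt
Reagents that add atoms: none
Why: Heterogeneous hydrogenolysis should cleave the three aryl benzyl ethers under neutral conditions, under which the cyclic C2–O1 ether and the hindered C4 ketone of a flavanone are normally retained and C2 cannot epimerise by base-induced ring opening.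

**Compound list**

1 | 1-(2,6-dihydroxy-4-methoxyphenyl)ethanone | CC(=O)c1c(O)cc(OC)cc1O | starting material
2 | 2-hydroxybenzyl alcohol | OCc1ccccc1O | starting material
3 | 1-[2,6-dihydroxy-3,5-bis(2-hydroxybenzyl)-4-methoxyphenyl]ethanone | CC(=O)c1c(O)c(Cc2ccccc2O)c(OC)c(Cc2ccccc2O)c1O | intermediate
4 | benzyl bromide | BrCc1ccccc1 | starting material
5 | 1-{2,6-bis(benzyloxy)-3,5-bis[2-(benzyloxy)benzyl]-4-methoxyphenyl}ethanone | CC(=O)c1c(OCc2ccccc2)c(Cc2ccccc2OCc2ccccc2)c(OC)c(Cc2ccccc2OCc2ccccc2)c1OCc1ccccc1 | intermediate
6 | 2,2,2-trifluoroethyl trifluoroacetate | O=C(OCC(F)(F)F)C(F)(F)F | starting material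
7 | 4-acetamidobenzenesulfonyl azide | CC(=O)Nc1ccc(cc1)S(=O)(=O)N=[N+]=[N-] | starting material
8 | 1-{2,6-bis(benzyloxy)-3,5-bis[2-(benzyloxy)benzyl]-4-methoxyphenyl}-4,4,4-trifluorobutane-1,3-dione | O=C(CC(=O)C(F)(F)F)c1c(OCc2ccccc2)c(Cc2ccccc2OCc2ccccc2)c(OC)c(Cc2ccccc2OCc2ccccc2)c1OCc1ccccc1 | intermediate
9 | 1-{2,6-bis(benzyloxy)-3,5-bis[2-(benzyloxy)benzyl]-4-methoxyphenyl}-2-diazoethanone | [N-]=[N+]=CC(=O)c1c(OCc2ccccc2)c(Cc2ccccc2OCc2ccccc2)c(OC)c(Cc2ccccc2OCc2ccccc2)c1OCc1ccccc1 | intermediate
10 | (2S)-5-(benzyloxy)-6,8-bis[2-(benzyloxy)benzyl]-7-methoxy-2-phenylchroman-4-one | COc1c(Cc2ccccc2OCc2ccccc2)c(OCc2ccccc2)c2c(c1Cc1ccccc1OCc1ccccc1)O[C@H](c1ccccc1)CC2=O | intermediate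
11 | 7-methoxydichamanetin, (2S)-5-hydroxy-6,8-bis(2-hydroxybenzyl)-7-methoxy-2-phenylchroman-4-one | COc1c(Cc2ccccc2O)c(O)c2c(c1Cc1ccccc1O)O[C@H](c1ccccc1)CC2=O | target

Total step count: 5
Longest linear sequence: 5 steps (1 → 3 → 5 → 9 → 10 → 11)

**Steps most likely to fail**

Step 4. The carbene may be captured by the lone pair of the flanking ether oxygen and rearrange by 1,2-benzyl shift faster than it inserts, and the catalyst may discriminate the two enantiotopic benzylic hydrogens poorly. The fallback closes ring C by oxa-Michael addition instead and sets out from 5. Chelation-directed cleavage of one benzyl ether ortho to the acetyl group (MgBr2·OEt2, toluene–Et2O, reflux) should give 1-{2-(benzyloxy)-3,5-bis[2-(benzyloxy)benzyl]-6-hydroxy-4-methoxyphenyl}ethanone F1. Claisen–Schmidt condensation with benzaldehyde (KOH, EtOH, rt) should give the 2'-hydroxychalcone (E)-1-{2-(benzyloxy)-3,5-bis[2-(benzyloxy)benzyl]-6-hydroxy-4-methoxyphenyl}-3-phenylprop-2-en-1-one F2. Cyclisation with NaOAc in refluxing EtOH should give racemic 5-(benzyloxy)-6,8-bis[2-(benzyloxy)benzyl]-7-methoxy-2-phenylchroman-4-one F3. Preparative HPLC on an amylose tris(3,5-dimethylphenylcarbamate) chiral stationary phase separates 10 from (2R)-5-(benzyloxy)-6,8-bis[2-(benzyloxy)benzyl]-7-methoxy-2-phenylchroman-4-one F4, which is recycled to F3 by base-mediated ring opening and closure. The fallback comes back to the route at 10.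

Step 1. The quinone methide may oligomerise or alkylate the side-arm phenols of the product, or the reaction may stop after one benzylation, leaving inseparable mixtures. The fallback replaces electrophilic benzylation by cross-coupling and sets out from 1. Ring bromination at both free positions (Br2, 2 equiv, AcOH, rt) should give 1-(3,5-dibromo-2,6-dihydroxy-4-methoxyphenyl)ethanone F5. O-benzylation (benzyl bromide, K2CO3, DMF, 70 °C) should give 1-[2,6-bis(benzyloxy)-3,5-dibromo-4-methoxyphenyl]ethanone F6. Double Negishi coupling (Pd(OAc)2, SPhos, THF, 60 °C) with [2-(benzyloxy)benzyl]zinc bromide F7, made from commercial 2-(benzyloxy)benzyl bromide with zinc dust and LiCl in THF at 0 °C, should give 5 directly. The fallback comes back at 5 and bypasses 3 and step 2.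

Step 5. Reductive cleavage of the benzylic C2–O1 bond (opening to the dihydrochalcone) or reduction of the C4 carbonyl may compete with slow removal of the hindered 5-O-benzyl group. The fallback replaces hydrogenolysis by Lewis-acid ionisation of the benzyl ethers with a cation scavenger: from 10, BCl3 and pentamethylbenzene in CH2Cl2 at −78 °C, then methanol quench, should give 11 directly without any reducing agent.

**Further compounds**

F1 | step 4 | 1-{2-(benzyloxy)-3,5-bis[2-(benzyloxy)benzyl]-6-hydroxy-4-methoxyphenyl}ethanone | CC(=O)c1c(O)c(Cc2ccccc2OCc2ccccc2)c(OC)c(Cc2ccccc2OCc2ccccc2)c1OCc1ccccc1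
F2 | step 4 | (E)-1-{2-(benzyloxy)-3,5-bis[2-(benzyloxy)benzyl]-6-hydroxy-4-methoxyphenyl}-3-phenylprop-2-en-1-one | O=C(/C=C/c1ccccc1)c1c(O)c(Cc2ccccc2OCc2ccccc2)c(OC)c(Cc2ccccc2OCc2ccccc2)c1OCc1ccccc1
F3 | step 4 | racemic 5-(benzyloxy)-6,8-bis[2-(benzyloxy)benzyl]-7-methoxy-2-phenylchroman-4-one | COc1c(Cc2ccccc2OCc2ccccc2)c(OCc2ccccc2)c2c(c1Cc1ccccc1OCc1ccccc1)OC(c1ccccc1)CC2=O
F4 | step 4 | (2R)-5-(benzyloxy)-6,8-bis[2-(benzyloxy)benzyl]-7-methoxy-2-phenylchroman-4-one | COc1c(Cc2ccccc2OCc2ccccc2)c(OCc2ccccc2)c2c(c1Cc1ccccc1OCc1ccccc1)O[C@@H](c1ccccc1)CC2=O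
F5 | step 1 | 1-(3,5-dibromo-2,6-dihydroxy-4-methoxyphenyl)ethanone | CC(=O)c1c(O)c(Br)c(OC)c(Br)c1O
F6 | step 1 | 1-[2,6-bis(benzyloxy)-3,5-dibromo-4-methoxyphenyl]ethanone | CC(=O)c1c(OCc2ccccc2)c(Br)c(OC)c(Br)c1OCc1ccccc1
F7 | step 1 | [2-(benzyloxy)benzyl]zinc bromide | Br[Zn]Cc1ccccc1OCc1ccccc1
F0 | step 5 | none | none
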